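**Plan**

1. Retrosynthesis: the furan O1–C2 bond of radermachol is opened first (cyclodehydration of a C9b hydroxyl onto a side-chain ketone). The seven-membered ring is then cut at C3–C3a and at C4–C(=O) while one C3–C(=O) bond is restored, which returns a 2-acylindane-1,3-dione and 1,4-naphthoquinone. The acylindanedione is cut at its two ring C–C(=O) bonds into a phthalate diester and mesityl oxide.
2. Enabling feature (naphtho[1,2-b]furan numbering O1, C2, C3, C3a, C4, C5, C5a–C9a, C9b): the seven-membered ring is C3, C3a and C4 plus an o-phthaloyl unit (two carbonyl carbons on one benzene ring). C3a–C4, flanked by the oxygenated C9b and C5, is the C2–C3 bond of a 1,4-naphthoquinone, so the ring is an indane-1,3-dione enlarged by two quinone carbons.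
3. Forward: dimethyl phthalate 1 and mesityl oxide 2 give, through diketo ester 3, the five-membered dione ring of 4. Quinone 5 is then inserted into a ring C–C(=O) bond of 4 (through 6 and 7) to give the seven-membered ring of 8. The furan ring is closed last to give radermachol 9.
4. Stereochemistry: the target has no stereocentre and its only side-chain alkene carries two identical methyl groups, so nothing has to be controlled; the stereocentres of 7 are transient.

Key step: step 2

Remark: radermachol 9 is drawn as the C5-keto, ring-enol tautomer of the target SMILES; the 5-hydroxy diketone form delivered by furan closure is its prototropic tautomer across the C5–O···H···O hydrogen bond and is taken as the same compound (3, 4 and 8 are likewise written in one tautomeric form).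

**Route**

Step 1
Reactants: 1 dimethyl phthalate; 2 mesityl oxide (4-methylpent-3-en-2-one)
Product: 4 2-(3-methylbut-2-enoyl)indane-1,3-dione, via diketo ester 3 (not isolated)
Conditions: NaOMe (1.2 equiv), toluene, 100 °C, slow addition of 2, MeOH distilled off; then 1 M HCl, 0 °C
Reagents that add atoms: none
Why: Crossed Claisen condensation of the methyl-ketone enolate of 2 with one ester group of 1 gives diketo ester 3, whose doubly activated methylene closes onto the second ester (Dieckmann-type, 5-exo-trig), the classical route to 2-acylindane-1,3-diones; precipitation of the sodium enolate of the strongly acidic trione pulls the reversible side equilibria of the enone (methoxide conjugate addition, γ-deprotonation) towards α′-acylation, and no stereocentre is formed.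

Step 2
Reactants: 4 2-(3-methylbut-2-enoyl)indane-1,3-dione; 5 1,4-naphthoquinone
Product: 8 ring-expanded naphthalene-1,4-diol triketone, via Michael adduct 6 (not isolated), via cyclobutanol 7 (not isolated)
Conditions: Cs2CO3 (0.1 equiv), MeCN, 23 °C, Ar; then Cs2CO3 (1.5 equiv), 60 °C; 1 M HCl, 0 °C
Reagents that add atoms: none
Why: Proposed new method: the catalytic caesium enolate of the strongly acidic trione 4 should add through its central carbon to a quinone CH of 5 (C3–C3a bond), proton transfer from 4 giving adduct 6 (naphthalenediol tautomer) until the quinone is consumed; with excess carbonate, 6 should react through its 2,3-dihydro-1,4-dione enolate, whose carbon (the future C4) attacks a ring carbonyl on the adjacent, now non-enolisable quaternary centre in a 4-exo-trig aldol (C4–carbonyl bond) to give cyclobutanolate 7. Retro-aldol (Grob-type) cleavage of the old C3–carbonyl bond of 7, the bond shared by its four- and five-membered rings, then produces the seven-membered ring by two-carbon ring expansion and not by direct closure, releases a carbanion stabilised by the remaining ring carbonyl and the enoyl group, and becomes irreversible when the dihydro-dione enolises to the naphthalene-1,4-diol 8. The closest known reactions are the abnormal Michael reaction (1,3-acyl shift through a four-membered intermediate), the acyl-alkylation of arynes and acetylenedicarboxylates by cyclic β-dicarbonyl compounds, and the retro-aldol half of the de Mayo reaction. No stereocentre remains in 8 and those of 7 are transient, so nothing needs to be controlled. Chemoselectivity is the requirement: the aldol must strike one of the two equivalent ring carbonyls, which sit in a strained five-membered 1,3-dione and are more electrophilic than the single β,β-dimethyl enone carbonyl (attack there would only shift the enoyl group to C4), while acyl transfer to the neighbouring naphthoxide oxygen and reversal of the conjugate addition should be reversible detours (Baker–Venkataraman-type return, re-addition) that drain into the irreversible C–C insertion in an aprotic medium free of nucleophilic base.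

Step 3
Reactants: 8 ring-expanded naphthalene-1,4-diol triketone
Product: 9 radermachol
Conditions: p-TsOH·H2O (5 mol %), toluene, 80 °C, Ar
Reagents that add atoms: none
Why: Acid-catalysed cyclodehydration of an o-hydroxyaryl 1,3-diketone to a 3-acylfuran (Paal–Knorr-type closure, the second stage of the classical quinone/β-diketone naphthofuran synthesis): the C9b hydroxyl adds 5-exo-trig to the side-chain carbonyl, water is lost across C2–C3, only this carbonyl can close because the ring carbonyl on C3 would give a bridged furan, and the 5-hydroxy diketone formed is the tautomer of 9; no stereocentre is created.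

**Compound list**

1 | dimethyl phthalate | COC(=O)c1ccccc1C(=O)OC | starting material
2 | mesityl oxide (4-methylpent-3-en-2-one) | CC(C)=CC(C)=O | starting material
3 | methyl 2-(5-methyl-3-oxohex-4-enoyl)benzoate (diketo ester) | COC(=O)c1ccccc1C(=O)CC(=O)C=C(C)C | intermediate (not isolated)
4 | 2-(3-methylbut-2-enoyl)indane-1,3-dione (triketo form; strongly enolised) | CC(C)=CC(=O)C1C(=O)c2ccccc2C1=O | intermediate
5 | 1,4-naphthoquinone | O=C1C=CC(=O)c2ccccc12 | starting material
6 | 2-(1,4-dihydroxynaphthalen-2-yl)-2-(3-methylbut-2-enoyl)indane-1,3-dione (Michael adduct, naphthalenediol tautomer) | CC(C)=CC(=O)C1(C(=O)c2ccccc2C1=O)c1cc(O)c2ccccc2c1O | intermediate (not isolated)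
7 | cyclobutanol aldol adduct: four-membered ring made of indane C2, one former indane carbonyl carbon (now C–OH) and quinone C3 and C2, cis-fused to the indan-1-one and to the 2,3-dihydronaphthalene-1,4-dione; racemic mixture of ring-fusion diastereomers, all four stereocentres transient and left unspecified | CC(C)=CC(=O)C12C(=O)c3ccccc3C1(O)C1C2C(=O)c2ccccc2C1=O | intermediate (not isolated)
8 | ring-expanded triketone: naphthalene-1,4-diol whose C2 and C3 are bridged by C(3-methylbut-2-enoyl)=C(OH)–(o-C6H4)–C(=O) in a seven-membered ring, the acyl-bearing carbon on C2 and the aryl ketone on C3 (ring-enol form) | CC(C)=CC(=O)C1=C(O)c2ccccc2C(=O)c2c(O)c3ccccc3c(O)c21 | intermediate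
9 | radermachol: 2-(2-methylprop-1-enyl)naphtho[1,2-b]furan with an o-phthaloyl unit bridging C3 and C4 (seven-membered ring), C5 keto and ring-enol tautomer | CC(C)=Cc1oc2c3c(c(O)c4ccccc4c(=O)c13)C(=O)c1ccccc1-2 | target

**Step count and risks**

Total steps: 3. Longest linear sequence: 3 steps (1 and 2 to 4, then 8, then 9).

Steps most likely to fail:

1. Step 2 (new method). The four-membered aldol may be too slow. The adduct could then be lost by reversal of the conjugate addition with base-induced decay of the quinone, by acyl transfer from the crowded quaternary carbon to the naphthoxide oxygen, or by migration of the enoyl group instead of a ring acyl group. The fallback uses known reactions only, sets out from 1,4-naphthoquinone 5 and mesityl oxide 2, and comes back at 8. Photochemical Friedel–Crafts acylation of 5 with methyl 2-formylbenzoate (350 nm or visible light, benzene) should give methyl 2-(1,4-dihydroxynaphthalene-2-carbonyl)benzoate F1, which Ag2O oxidises to the acylquinone methyl 2-(1,4-dioxo-1,4-dihydronaphthalene-2-carbonyl)benzoate F2. Kinetic enolisation of 2 (LiN(i-Pr)2, Me3SiCl, THF, −78 °C) gives trimethyl[(4-methylpenta-1,3-dien-2-yl)oxy]silane F3. F3 should add in Mukaiyama–Michael fashion to the free quinone carbon of F2 (MeCN, 0 °C) and give, after neutral aqueous work-up (no acid, so the 2-oxoalkyl naphthol does not close to a furan), methyl 2-[1,4-dihydroxy-3-(4-methyl-2-oxopent-3-en-1-yl)naphthalene-2-carbonyl]benzoate F4. Excess LiN(SiMe3)2 in THF then closes the seven-membered ring by Claisen (Dieckmann-type) attack of the ketone α-carbon on the aryl ester and gives 8 after acidification. In this order the C4–carbonyl bond is made first, C3–C3a by conjugate addition and C3–carbonyl last, so no four-membered intermediate is needed.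

2. Step 1. Mesityl oxide may be deprotonated at a γ-methyl group and self-condense under the hot alkoxide conditions, and the enoyl trione may cyclise by oxa-Michael addition during acidification. The fallback sets out from dimethyl phthalate 1 and comes back at 4. Claisen condensation of 1 with methyl acetate (NaOMe, toluene) gives methyl 1,3-dioxo-2,3-dihydro-1H-indene-2-carboxylate F5 as its sodium salt. Aqueous HCl at 70 °C hydrolyses and decarboxylates it to indane-1,3-dione F6. Acylation of F6 with 3-methylbut-2-enoic acid (DCC, DMAP, CH2Cl2; O-acylation followed by the 4-(dimethylamino)pyridine-mediated O-to-C acyl shift) gives 4 without any enolate of mesityl oxide.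

3. Step 3. Under acid the ring-enol hydroxyl may add to the dimethylvinyl ketone (six-membered oxa-Michael closure to a dihydropyranone), or the side-chain alkene may be hydrated, in competition with furan closure. The fallback sets out from 8 and comes back at 9. Treatment with Ac2O, Et3N and catalytic DMAP (CH2Cl2, 23 to 40 °C) should acetylate the side-chain enol and turn it into a leaving group. The C9b oxygen then closes the furan by conjugate addition–elimination under basic conditions, the C5 oxygen being acetylated at the same time, to give radermachol acetate F7. Brief K2CO3 in MeOH at 0 °C removes the acetate and gives 9. Acetylated material that has not cyclised returns to 8 in the same methanolysis and can be recycled.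

Further compounds
F1 | step 2 | methyl 2-(1,4-dihydroxynaphthalene-2-carbonyl)benzoate | COC(=O)c1ccccc1C(=O)c1cc(O)c2ccccc2c1O
F2 | step 2 | methyl 2-(1,4-dioxo-1,4-dihydronaphthalene-2-carbonyl)benzoate | COC(=O)c1ccccc1C(=O)C1=CC(=O)c2ccccc2C1=O
F3 | step 2 | trimethyl[(4-methylpenta-1,3-dien-2-yl)oxy]silane | C=C(O[Si](C)(C)C)C=C(C)C
F4 | step 2 | methyl 2-[1,4-dihydroxy-3-(4-methyl-2-oxopent-3-en-1-yl)naphthalene-2-carbonyl]benzoate | COC(=O)c1ccccc1C(=O)c1c(O)c2ccccc2c(O)c1CC(=O)C=C(C)C
F5 | step 1 | methyl 1,3-dioxo-2,3-dihydro-1H-indene-2-carboxylate | COC(=O)C1C(=O)c2ccccc2C1=O
F6 | step 1 | indane-1,3-dione | O=C1CC(=O)c2ccccc21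
F7 | step 3 | radermachol acetate (5-acetoxy diketone form) | CC(C)=Cc1oc2c3ccccc3c(OC(C)=O)c3c2c1C(=O)c1ccccc1C3=O
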